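The runs were computed for substances that don't exist.

The substrate left in the flask at 4.0 d can be reckoned from one number read off the earlier runs, once that number is frozen.

the same everywhere: gas 28 mM (held)
- birch: substrate 0.037 M; initiator 3.1 mM; run made earlier
- ash: substrate 0.15 M; initiator 3.1 mM; run made earlier
- elm: substrate 0.074 M; initiator 6.2 mM; run made earlier
- flask: substrate 0.074 M; initiator 3.1 mM; time 4.0 d

| run | time / d | product / % | substrate / % |
|---|---|---|---|
| birch | 0.208 | 10 | 91 |
| birch | 0.625 | 30 | 66 |
| birch | 1.04 | 47 | 53 |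
| birch | 1.67 | 66 | 35 |
| birch | 2.50 | 79 | 20 |
| birch | 3.00 | 83 | 13 |
| ash | 0.500 | 17 | 84 |
| ash | 1.04 | 34 | 67 |
| ash | 1.67 | 53 | 48 |
| ash | 2.00 | 61 | 37 |
| ash | 2.50 | 74 | 30 |
| ash | 3.00 | 80 | 23 |
| elm | 0.625 | 36 | 66 |
| elm | 1.25 | 64 | 37 |
| elm | 2.08 | 82 | 16 |
| elm | 2.50 | 89 | 11 |
| elm | 3.00 | 93 | 6 |

(standard deviation of a reading: 1.5 percentage points)

- at the start none of the gas is in solution

1. amount of product in the flask at 4.0 d, in percent of the substrate charged
2. amount of substrate in the flask at 4.0 d, in percent of the substrate charged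
3. concentration of reagent at 4.0 d, in M

If substrate falls at a steady fraction per day (pseudo-first-order), the natural logarithm of charge over what is left, divided by time, stays constant. In birch this ratio is 0.665 d⁻¹ at 0.625 d and 0.680 d⁻¹ at 3.00 d, so freezing it looks fair. In ash it climbs from 0.385 d⁻¹ at 1.04 d to 0.490 d⁻¹ at 3.00 d, so the frozen value is rough.

The ratio is lower in ash than in birch, and the flask's substrate charge is twice that of birch and half that of ash. Their geometric mean, 0.577 d⁻¹, therefore serves the flask. Elm has the flask's substrate charge and twice its initiator, and reads 0.938 d⁻¹. That is 1.63 times the mean, a weak reading, since 6% of substrate carries a scatter of 1.5 percentage points. This reckoning assumes half order in initiator, as for chains ended in pairs, which brings elm down to 0.663 d⁻¹.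

Averaging the two gives 0.620 d⁻¹, the flask's apparent first-order constant. Substrate at 4.0 d is then 8.37%. Substrate and product readings add to about the charge, so product is 91.6%. Reagent stands in no reading. Taken as dissolved gas, it has the held 28 mM as a ceiling, and this reckoning goes no further.

The forecast gave 90% product, 9% substrate and 0.001 M reagent, “so this value is a weak guess”.

The flask holds 91.5% product, 8.51% substrate and 0.0185 M reagent.

    initiator → 2 initiating radical (k = 1.60 × 10⁻⁴ h⁻¹)
    substrate + initiating radical → capped initiator + first chain carrier (k = 5.90 × 10⁵ M⁻¹ s⁻¹)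
    reagent + first chain carrier → product + second chain carrier (k = 29000 M⁻¹ s⁻¹)
    substrate + second chain carrier → released group + first chain carrier (k = 11000 M⁻¹ s⁻¹)
    2 second chain carrier → ended chains A (k = 3.00 × 10⁸ M⁻¹ s⁻¹)
    2 first chain carrier → ended chains B (k = 2.10 × 10⁷ M⁻¹ s⁻¹)
    2 reagent → homo dimer (k = 1.50 M⁻¹ h⁻¹)
    gas ⇌ reagent, rate k8*(csat - [reagent]) (kL = 0.170 h⁻¹)
    reagent ⇌ dormant form (K = 6.80, k = 0.0310 h⁻¹)

The flask's substrate gives a constant of 0.616 d⁻¹. In the flask, second chain carrier stands at 6.09 × 10⁻¹⁰ M at 0.400 d and 6.72 × 10⁻¹⁰ M at 4.00 d, and 98% of the initiator remains at the end. A neighbouring flask, the same in all else, charges 0.0053 M of initiator. Half order takes 0.620 d⁻¹ to 0.811 d⁻¹, which leaves 3.90% of substrate at 4.0 d. The neighbour holds 3.93% of substrate.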